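**Strategy.** Ring atoms are numbered C1 (carries the side chain), C2 (CH2), C3/C4 (epoxide, methyl on C4), C5 and C6 (ester-bearing carbons). Everything rests on closing the six-membered ring through the C5–C6 bond by a titanocene-mediated reductive pinacol coupling of an acyclic (Z)-enal aldehyde. The step exploits the vicinal C5/C6 dioxygenation of the carbocycle, a pinacol retron. In one operation it forms the carbocycle, installs both carbinol centres of the trans-diol under control of the C1 stereocentre, and leaves the C3=C4 alkene for the late epoxide. The precursor, a (2Z)-2-methylhex-2-enedial carrying the silylated side chain at C1, is assembled from fumaraldehyde monoacetal by organocatalytic Michael addition, α-methylenation, Brown allylation and Still–Gennari olefination.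

Key step: step 12

Remark: the D-fructose-derived Shi ketone is assumed to give the (R)-epoxide from the 2-methylalk-2-ene terminus, as it does for other prenyl-type alkenes; all reagents named are taken as purchasable.

Step 1
Reactants: 1 (E)-4,4-dimethoxybut-2-enal; 2 dimethyl malonate
Product: 3 dimethyl 2-[(2S)-1,1-dimethoxy-4-oxobutan-2-yl]propanedioate
Conditions: (R)-2-{bis[3,5-bis(trifluoromethyl)phenyl](trimethylsilyloxy)methyl}pyrrolidine (10 mol%), EtOH, 0 °C
Reagents that add atoms: none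
Why: Iminium-ion catalysed Michael addition of a malonate to an enal (Jørgensen–Hayashi type), in which the (R)-diarylprolinol silyl ether shields one face of the (E)-iminium ion so that the malonate should add to the β-carbon from the open face and set C1 as drawn.

Step 2
Reactants: 3 dimethyl 2-[(2S)-1,1-dimethoxy-4-oxobutan-2-yl]propanedioate
Product: 4 dimethyl 2-[(2R)-3-formyl-1,1-dimethoxybut-3-en-2-yl]propanedioate
Conditions: 37% aq. CH2O, pyrrolidine (10 mol%), EtCO2H (10 mol%), i-PrOH, 45 °C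
Reagents that add atoms: formaldehyde, C=O
Why: Amine-catalysed Mannich condensation–elimination (α-methylenation of an aldehyde) turns the α-CH2 into the exocyclic methylene; the product can no longer form an enamine, so C1 is protected from retro-Michael erosion.

Step 3
Reactants: 4 dimethyl 2-[(2R)-3-formyl-1,1-dimethoxybut-3-en-2-yl]propanedioate
Product: 5 dimethyl 2-[(2R,4S)-4-hydroxy-1,1-dimethoxy-3-methylidenehept-6-en-2-yl]propanedioate
Conditions: (−)-Ipc2B(allyl) (1 M in pentane), Et2O, −78 °C; ethanolamine work-up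
Reagents that add atoms: (−)-B-allyldiisopinocampheylborane, C=CCB([C@@H]1C[C@@H]2C[C@H]([C@H]1C)C2(C)C)[C@@H]1C[C@@H]2C[C@H]([C@H]1C)C2(C)C
Why: Brown asymmetric allylboration through a closed chair transition state, in which the (+)-α-pinene-derived reagent should add to the Si face of the 2-substituted acrolein under reagent control and give the (S)-configured side-chain carbinol.

Step 4
Reactants: 5 dimethyl 2-[(2R,4S)-4-hydroxy-1,1-dimethoxy-3-methylidenehept-6-en-2-yl]propanedioate
Product: 6 dimethyl 2-[(2R,4S)-4-[(tert-butyldiphenylsilyl)oxy]-1,1-dimethoxy-3-methylidenehept-6-en-2-yl]propanedioate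
Conditions: TBDPSCl, imidazole, DMAP (cat.), DMF, rt to 40 °C
Reagents that add atoms: tert-butyl(chloro)diphenylsilane, CC(C)(C)[Si](Cl)(c1ccccc1)c1ccccc1
Why: Silyl ether formation with a group robust enough for the Krapcho, hydride and mildly acidic steps, which also keeps this hydroxyl from forming a lactol with the later C6 aldehyde.

Step 5
Reactants: 6 dimethyl 2-[(2R,4S)-4-[(tert-butyldiphenylsilyl)oxy]-1,1-dimethoxy-3-methylidenehept-6-en-2-yl]propanedioate
Product: 7 dimethyl 2-[(2R,4S)-4-[(tert-butyldiphenylsilyl)oxy]-1,1-dimethoxy-7-methyl-3-methylideneoct-6-en-2-yl]propanedioate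
Conditions: second-generation Grubbs catalyst (H2IMes)(PCy3)Cl2Ru=CHPh (5 mol%), 2-methylbut-2-ene (excess), CH2Cl2, 40 °C
Reagents that add atoms: 2-methylbut-2-ene, CC=C(C)C
Why: Olefin cross-metathesis, in which only the terminal monosubstituted alkene should engage the ruthenium carbene (the flanked 1,1-disubstituted methylidene is too hindered) and isopropylidene transfer from the excess alkene gives the prenyl terminus.

Step 6
Reactants: 7 dimethyl 2-[(2R,4S)-4-[(tert-butyldiphenylsilyl)oxy]-1,1-dimethoxy-7-methyl-3-methylideneoct-6-en-2-yl]propanedioate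
Product: 8 methyl (3R,5S)-5-[(tert-butyldiphenylsilyl)oxy]-3-(dimethoxymethyl)-8-methyl-4-methylidenenon-7-enoate
Conditions: LiCl, H2O, DMSO, 140 °C
Reagents that add atoms: none
Why: Krapcho dealkoxycarbonylation (chloride SN2 demethylation, then decarboxylation) under neutral conditions that should leave the acetal, the silyl ether and the non-enolisable C1 centre untouched.

Step 7
Reactants: 8 methyl (3R,5S)-5-[(tert-butyldiphenylsilyl)oxy]-3-(dimethoxymethyl)-8-methyl-4-methylidenenon-7-enoate
Product: 9 (3R,5S)-5-[(tert-butyldiphenylsilyl)oxy]-3-(dimethoxymethyl)-8-methyl-4-methylidenenon-7-enal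
Conditions: i-Bu2AlH (1.1 equiv), CH2Cl2, −78 °C; Rochelle salt work-up
Reagents that add atoms: none
Why: Low-temperature DIBAL-H half-reduction of the methyl ester, which stops at the tetrahedral aluminium hemiacetal and releases the aldehyde on work-up.

Step 8
Reactants: 9 (3R,5S)-5-[(tert-butyldiphenylsilyl)oxy]-3-(dimethoxymethyl)-8-methyl-4-methylidenenon-7-enal
Product: 10 ethyl (2Z,5R,7S)-7-[(tert-butyldiphenylsilyl)oxy]-5-(dimethoxymethyl)-2,10-dimethyl-6-methylideneundeca-2,9-dienoate
Conditions: (CF3CH2O)2P(O)CH(CH3)CO2Et, KN(SiMe3)2, 18-crown-6, THF, −78 °C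
Reagents that add atoms: ethyl 2-[bis(2,2,2-trifluoroethoxy)phosphoryl]propanoate, CCOC(=O)C(C)P(=O)(OCC(F)(F)F)OCC(F)(F)F
Why: Still–Gennari variant of the Horner–Wadsworth–Emmons olefination, in which the electron-poor phosphonate with a dissociated potassium counter-ion eliminates kinetically and should give the (Z)-2-methyl enoate, placing C2 and C5 cis on the future ring alkene.

Step 9
Reactants: 10 ethyl (2Z,5R,7S)-7-[(tert-butyldiphenylsilyl)oxy]-5-(dimethoxymethyl)-2,10-dimethyl-6-methylideneundeca-2,9-dienoate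
Product: 11 (2Z,5R,7S)-7-[(tert-butyldiphenylsilyl)oxy]-5-(dimethoxymethyl)-2,10-dimethyl-6-methylideneundeca-2,9-dien-1-ol
Conditions: i-Bu2AlH (2.5 equiv), CH2Cl2, −78 to 0 °C
Reagents that add atoms: none
Why: 1,2-Reduction of the enoate by DIBAL-H gives the allylic alcohol without touching the alkene geometry.

Step 10
Reactants: 11 (2Z,5R,7S)-7-[(tert-butyldiphenylsilyl)oxy]-5-(dimethoxymethyl)-2,10-dimethyl-6-methylideneundeca-2,9-dien-1-ol
Product: 12 (2R,4Z)-2-[(3S)-3-[(tert-butyldiphenylsilyl)oxy]-6-methylhepta-1,5-dien-2-yl]-6-hydroxy-5-methylhex-4-enal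
Conditions: LiBF4, MeCN–H2O (98:2), rt
Reagents that add atoms: water, O
Why: Mild Lewis-acid-promoted acetal hydrolysis frees the C6 aldehyde under conditions that should not epimerise C1, move the β,γ-alkene into conjugation or cleave the TBDPS ether.

Step 11
Reactants: 12 (2R,4Z)-2-[(3S)-3-[(tert-butyldiphenylsilyl)oxy]-6-methylhepta-1,5-dien-2-yl]-6-hydroxy-5-methylhex-4-enal
Product: 13 (2Z,5R)-5-[(3S)-3-[(tert-butyldiphenylsilyl)oxy]-6-methylhepta-1,5-dien-2-yl]-2-methylhex-2-enedial
Conditions: MnO2 (activated, excess), CH2Cl2, rt; used at once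
Reagents that add atoms: none
Why: Allylic alcohol oxidation with MnO2 is selective for the allylic hydroxyl and neutral, so the (Z)-enal geometry and the α-stereocentre of the other aldehyde should survive.

Step 12
Reactants: 13 (2Z,5R)-5-[(3S)-3-[(tert-butyldiphenylsilyl)oxy]-6-methylhepta-1,5-dien-2-yl]-2-methylhex-2-enedial
Product: 15 (1R,2R,6R)-6-[(3S)-3-hydroxy-6-methylhepta-1,5-dien-2-yl]-3-methylcyclohex-3-ene-1,2-diol, via bis-silyl ether 14 (not isolated)
Conditions: Cp2TiCl2 (10 mol%), i-PrMgCl then PhMgBr (10 mol% each, gives Cp2TiPh), Zn, Me3SiCl, THF, rt, slow addition of 13 at high dilution; then Bu4NF, THF, 40 °C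
Reagents that add atoms: none
Why: Cp2TiPh (trivalent titanium) transfers one electron to the enal and then to the aliphatic aldehyde, the two titanoxy-substituted carbon radicals combine to form C5–C6, Me3SiCl silylates the titanium diolate and Zn returns the metal to the trivalent state. The closest known reactions are the titanocene-catalysed trans-selective pinacol cyclisation of dialdehydes and the low-valent titanium pinacol closure of an enal onto an aldehyde. The six-membered ring closes in a 6-exo-trig mode with both oxygens exocyclic and the (Z)-alkene C3=C4 inside the tether. C6 should be set trans to the side chain because C1 holds its branch equatorial in the half-chair transition state and the bulky titanoxy group on C6 also goes equatorial; C5 should be set trans to the C6 oxygen because allylic 1,3-strain in the (Z)-enal keeps its oxygen pointing away from C2 (pseudo-equatorial) and the two large O–Ti groups avoid a syn, chelate-like arrangement. The step needs trans over cis diol selectivity, cyclisation over intermolecular coupling and a (Z)-alkene at ring closure; the non-chelating bulky titanium, slow addition at high dilution and the fact that only the (Z)-isomer can reach the ring should secure these, and fluoride then removes the two trimethylsilyl groups and the TBDPS ether.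

Step 13
Reactants: 15 (1R,2R,6R)-6-[(3S)-3-hydroxy-6-methylhepta-1,5-dien-2-yl]-3-methylcyclohex-3-ene-1,2-diol
Product: 16 (1R,2R,6R)-3-methyl-6-[(3S)-6-methyl-3-{[(2Z)-2-methylbut-2-enoyl]oxy}hepta-1,5-dien-2-yl]cyclohex-3-ene-1,2-diyl bis[(2Z)-2-methylbut-2-enoate]
Conditions: angelic acid, 2,4,6-trichlorobenzoyl chloride, Et3N, toluene, rt; then 15, 80 °C (no DMAP)
Reagents that add atoms: angelic acid [(2Z)-2-methylbut-2-enoic acid], C/C=C(/C)C(=O)O
Why: Yamaguchi-type mixed-anhydride esterification run without a nucleophilic catalyst, conditions known to acylate hindered secondary alcohols with angelic acid without Z to E isomerisation, with heat driving all three hydroxyls to the ester.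

Step 14
Reactants: 16 (1R,2R,6R)-3-methyl-6-[(3S)-6-methyl-3-{[(2Z)-2-methylbut-2-enoyl]oxy}hepta-1,5-dien-2-yl]cyclohex-3-ene-1,2-diyl bis[(2Z)-2-methylbut-2-enoate]
Product: 17 (1R,2R,6R)-6-[(3S)-4-[(2R)-3,3-dimethyloxiran-2-yl]-3-{[(2Z)-2-methylbut-2-enoyl]oxy}but-1-en-2-yl]-3-methylcyclohex-3-ene-1,2-diyl bis[(2Z)-2-methylbut-2-enoate]
Conditions: D-fructose-derived Shi ketone (30 mol%), Oxone (KHSO5, limiting), K2CO3, Bu4NHSO4 (cat.), MeCN–CH2(OMe)2/aq. Na2B4O7 buffer (pH 10.5), 0 °C
Reagents that add atoms: potassium peroxymonosulfate, [K+].OOS(=O)(=O)[O-]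
Why: Shi asymmetric epoxidation, in which the chiral dioxirane should react fastest with the unhindered electron-rich side-chain trisubstituted alkene through a spiro transition state that gives the (R)-epoxide, while the ring alkene (deactivated and shielded by its allylic ester) and the conjugated angelate alkenes stay intact at limited oxidant.

Step 15
Reactants: 17 (1R,2R,6R)-6-[(3S)-4-[(2R)-3,3-dimethyloxiran-2-yl]-3-{[(2Z)-2-methylbut-2-enoyl]oxy}but-1-en-2-yl]-3-methylcyclohex-3-ene-1,2-diyl bis[(2Z)-2-methylbut-2-enoate]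
Product: 18 (1S,2S,3R,4R,6S)-4-[(3S)-4-[(2R)-3,3-dimethyloxiran-2-yl]-3-{[(2Z)-2-methylbut-2-enoyl]oxy}but-1-en-2-yl]-1-methyl-7-oxabicyclo[4.1.0]heptane-2,3-diyl bis[(2Z)-2-methylbut-2-enoate] (CNP0258231.1)
Conditions: dimethyldioxirane (1.1 equiv, acetone solution), CH2Cl2, −20 to 0 °C
Reagents that add atoms: dimethyldioxirane, CC1(C)OO1
Why: Electrophilic epoxidation by the sterically demanding dioxirane should occur at the remaining trisubstituted ring alkene anti to the adjacent C5 angeloyloxy group (substrate control), which places the epoxide oxygen trans to the C5 oxygen as in the target, the 1,1-disubstituted and conjugated alkenes being much less reactive.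

**Compound list**

1 | (E)-4,4-dimethoxybut-2-enal (fumaraldehyde mono(dimethyl acetal)) | COC(OC)/C=C/C=O | starting material
2 | dimethyl malonate | COC(=O)CC(=O)OC | starting material
3 | dimethyl 2-[(2S)-1,1-dimethoxy-4-oxobutan-2-yl]propanedioate | O=CC[C@H](C(OC)OC)C(C(=O)OC)C(=O)OC | intermediate
4 | dimethyl 2-[(2R)-3-formyl-1,1-dimethoxybut-3-en-2-yl]propanedioate | C=C(C=O)[C@H](C(OC)OC)C(C(=O)OC)C(=O)OC | intermediate
5 | dimethyl 2-[(2R,4S)-4-hydroxy-1,1-dimethoxy-3-methylidenehept-6-en-2-yl]propanedioate | C=C([C@H](CC=C)O)[C@H](C(OC)OC)C(C(=O)OC)C(=O)OC | intermediate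
6 | dimethyl 2-[(2R,4S)-4-[(tert-butyldiphenylsilyl)oxy]-1,1-dimethoxy-3-methylidenehept-6-en-2-yl]propanedioate | C=C([C@H](CC=C)O[Si](c1ccccc1)(c1ccccc1)C(C)(C)C)[C@H](C(OC)OC)C(C(=O)OC)C(=O)OC | intermediate
7 | dimethyl 2-[(2R,4S)-4-[(tert-butyldiphenylsilyl)oxy]-1,1-dimethoxy-7-methyl-3-methylideneoct-6-en-2-yl]propanedioate | C=C([C@H](CC=C(C)C)O[Si](c1ccccc1)(c1ccccc1)C(C)(C)C)[C@H](C(OC)OC)C(C(=O)OC)C(=O)OC | intermediate
8 | methyl (3R,5S)-5-[(tert-butyldiphenylsilyl)oxy]-3-(dimethoxymethyl)-8-methyl-4-methylidenenon-7-enoate | C=C([C@H](CC=C(C)C)O[Si](c1ccccc1)(c1ccccc1)C(C)(C)C)[C@H](C(OC)OC)CC(=O)OC | intermediate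
9 | (3R,5S)-5-[(tert-butyldiphenylsilyl)oxy]-3-(dimethoxymethyl)-8-methyl-4-methylidenenon-7-enal | C=C([C@H](CC=C(C)C)O[Si](c1ccccc1)(c1ccccc1)C(C)(C)C)[C@H](C(OC)OC)CC=O | intermediate
10 | ethyl (2Z,5R,7S)-7-[(tert-butyldiphenylsilyl)oxy]-5-(dimethoxymethyl)-2,10-dimethyl-6-methylideneundeca-2,9-dienoate | C=C([C@H](CC=C(C)C)O[Si](c1ccccc1)(c1ccccc1)C(C)(C)C)[C@H](C(OC)OC)C/C=C(/C)C(=O)OCC | intermediate
11 | (2Z,5R,7S)-7-[(tert-butyldiphenylsilyl)oxy]-5-(dimethoxymethyl)-2,10-dimethyl-6-methylideneundeca-2,9-dien-1-ol | C=C([C@H](CC=C(C)C)O[Si](c1ccccc1)(c1ccccc1)C(C)(C)C)[C@H](C(OC)OC)C/C=C(/C)CO | intermediate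
12 | (2R,4Z)-2-[(3S)-3-[(tert-butyldiphenylsilyl)oxy]-6-methylhepta-1,5-dien-2-yl]-6-hydroxy-5-methylhex-4-enal | C=C([C@H](CC=C(C)C)O[Si](c1ccccc1)(c1ccccc1)C(C)(C)C)[C@H](C=O)C/C=C(/C)CO | intermediate
13 | (2Z,5R)-5-[(3S)-3-[(tert-butyldiphenylsilyl)oxy]-6-methylhepta-1,5-dien-2-yl]-2-methylhex-2-enedial | C=C([C@H](CC=C(C)C)O[Si](c1ccccc1)(c1ccccc1)C(C)(C)C)[C@H](C=O)C/C=C(/C)C=O | intermediate
14 | tert-butyl({(3S)-6-methyl-2-[(1R,5R,6R)-4-methyl-5,6-bis(trimethylsilyloxy)cyclohex-3-en-1-yl]hepta-1,5-dien-3-yl}oxy)diphenylsilane | C=C([C@H](CC=C(C)C)O[Si](c1ccccc1)(c1ccccc1)C(C)(C)C)[C@H]1CC=C(C)[C@@H](O[Si](C)(C)C)[C@@H]1O[Si](C)(C)C | intermediate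
15 | (1R,2R,6R)-6-[(3S)-3-hydroxy-6-methylhepta-1,5-dien-2-yl]-3-methylcyclohex-3-ene-1,2-diol | C=C([C@H](CC=C(C)C)O)[C@H]1CC=C(C)[C@@H](O)[C@@H]1O | intermediate
16 | (1R,2R,6R)-3-methyl-6-[(3S)-6-methyl-3-{[(2Z)-2-methylbut-2-enoyl]oxy}hepta-1,5-dien-2-yl]cyclohex-3-ene-1,2-diyl bis[(2Z)-2-methylbut-2-enoate] | C=C([C@H](CC=C(C)C)OC(=O)/C(C)=C\C)[C@H]1CC=C(C)[C@@H](OC(=O)/C(C)=C\C)[C@@H]1OC(=O)/C(C)=C\C | intermediate
17 | (1R,2R,6R)-6-[(3S)-4-[(2R)-3,3-dimethyloxiran-2-yl]-3-{[(2Z)-2-methylbut-2-enoyl]oxy}but-1-en-2-yl]-3-methylcyclohex-3-ene-1,2-diyl bis[(2Z)-2-methylbut-2-enoate] | C=C([C@H](C[C@H]1OC1(C)C)OC(=O)/C(C)=C\C)[C@H]1CC=C(C)[C@@H](OC(=O)/C(C)=C\C)[C@@H]1OC(=O)/C(C)=C\C | intermediate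
18 | (1S,2S,3R,4R,6S)-4-[(3S)-4-[(2R)-3,3-dimethyloxiran-2-yl]-3-{[(2Z)-2-methylbut-2-enoyl]oxy}but-1-en-2-yl]-1-methyl-7-oxabicyclo[4.1.0]heptane-2,3-diyl bis[(2Z)-2-methylbut-2-enoate] (CNP0258231.1) | C=C([C@H](C[C@H]1OC1(C)C)OC(=O)/C(C)=C\C)[C@H]1C[C@@H]2O[C@]2(C)[C@@H](OC(=O)/C(C)=C\C)[C@@H]1OC(=O)/C(C)=C\C | target

**Step count.** Total: 15 steps. Longest linear sequence: 15 steps (from 1).

**Steps most likely to fail**

Step 12 (key pinacol closure). The enal may lose its (Z)-geometry before the ring closes, intermolecular coupling may compete, or the diol may form with the wrong relative configuration. The fallback sets out from 13 and replaces titanium by a chelating reductant followed by a stereoconvergent correction. SmI2 (THF, t-BuOH, −78 °C) should close the same bond and give a ring diol, drawn as the cis-diol silyl ether F1 (other C5/C6 diastereomers are carried along). MnO2 oxidation of the allylic C5 carbinol gives the 6-epi hydroxy enone F2. DBU equilibrates the α-hydroxy ketone centre to the equatorial hydroxy enone F3, with the hydroxyl trans to the side chain. Luche reduction (NaBH4, CeCl3·7H2O, MeOH, −78 °C) should deliver the pseudo-equatorial C5 alcohol and so the trans-diol silyl ether F4. Bu4NF then removes the TBDPS group and the route is rejoined at 15.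

Step 13 (triple angeloylation). The angeloyl unit may isomerise from Z to E (tiglate formation), and acylation of the hindered vicinal diol may stop short. The fallback sets out from 15 and builds the Z-alkenes in place. Esterification with 2-[bis(2,2,2-trifluoroethoxy)phosphoryl]propanoic acid (EDC·HCl, DMAP, CH2Cl2) gives the tris(phosphonopropanoate) F5. A threefold Still–Gennari olefination with acetaldehyde (KN(SiMe3)2, 18-crown-6, THF, −78 °C) should then form each (2Z)-2-methylbut-2-enoate, and the route is rejoined at 16.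

Step 15 (ring epoxidation). Facial selectivity may be poor (oxygen delivered syn to the C5 ester), or the 1,1-disubstituted alkene may compete. The fallback sets out from 17 and replaces substrate control by catalyst control. The L-fructose-derived enantiomer of the Shi ketone with Oxone (buffered MeCN–CH2(OMe)2/water, 0 °C) is expected to favour the same anti face through its spiro transition state while ignoring the 1,1-disubstituted alkene. This leads directly to 18 and makes no new compound.

**Further compounds**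

F1 | step 12 | (1S,2R,6R)-6-[(3S)-3-[(tert-butyldiphenylsilyl)oxy]-6-methylhepta-1,5-dien-2-yl]-3-methylcyclohex-3-ene-1,2-diol | C=C([C@H](CC=C(C)C)O[Si](c1ccccc1)(c1ccccc1)C(C)(C)C)[C@H]1CC=C(C)[C@@H](O)[C@H]1O
F2 | step 12 | (5R,6S)-5-[(3S)-3-[(tert-butyldiphenylsilyl)oxy]-6-methylhepta-1,5-dien-2-yl]-6-hydroxy-2-methylcyclohex-2-en-1-one | C=C([C@H](CC=C(C)C)O[Si](c1ccccc1)(c1ccccc1)C(C)(C)C)[C@H]1CC=C(C)C(=O)[C@H]1O
F3 | step 12 | (5R,6R)-5-[(3S)-3-[(tert-butyldiphenylsilyl)oxy]-6-methylhepta-1,5-dien-2-yl]-6-hydroxy-2-methylcyclohex-2-en-1-one | C=C([C@H](CC=C(C)C)O[Si](c1ccccc1)(c1ccccc1)C(C)(C)C)[C@H]1CC=C(C)C(=O)[C@@H]1O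
F4 | step 12 | (1R,2R,6R)-6-[(3S)-3-[(tert-butyldiphenylsilyl)oxy]-6-methylhepta-1,5-dien-2-yl]-3-methylcyclohex-3-ene-1,2-diol | C=C([C@H](CC=C(C)C)O[Si](c1ccccc1)(c1ccccc1)C(C)(C)C)[C@H]1CC=C(C)[C@@H](O)[C@@H]1O
F5 | step 13 | (1R,2R,6R)-6-[(3S)-3-({2-[bis(2,2,2-trifluoroethoxy)phosphoryl]propanoyl}oxy)-6-methylhepta-1,5-dien-2-yl]-3-methylcyclohex-3-ene-1,2-diyl bis{2-[bis(2,2,2-trifluoroethoxy)phosphoryl]propanoate} | C=C([C@H](CC=C(C)C)OC(=O)C(C)P(=O)(OCC(F)(F)F)OCC(F)(F)F)[C@H]1CC=C(C)[C@@H](OC(=O)C(C)P(=O)(OCC(F)(F)F)OCC(F)(F)F)[C@@H]1OC(=O)C(C)P(=O)(OCC(F)(F)F)OCC(F)(F)F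
F0 | step 15 | none | none
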